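**Retrosynthetic overview** (atom numbers: C10 = ring carbon with CH3 and CH2CO2H; C5 = ring CH with the C(CH3)2CO2H arm on C4; C8 = ring-fusion C(CH3)O; C9 = ring-fusion CH; C11, C12 = pyran CH2; C13 = OC(CH3)(vinyl))
1. The route rests on the pyran ring O–C13–C12–C11–C9–C8, whose oxygen lies between two fully substituted carbons (C8, C13): this is the ring a ketone C=O draws across a C12=C11–C9=C8 diene.
2. Target ⇒ (ester cleavages, methylenation, ester → aldehyde, C9=C11 hydrogenation) ⇒ dihydropyran triester 13 ⇒ [4+2] of ethyl pyruvate 12 with vinylcyclohexene 11 (C12–C13 and C8–O).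
3. Diene 11 ⇒ enol triflate 10 (Stille vinylation) ⇒ ketone 6 (C8 methylation) ⇒ 2-methylcyclohex-2-enone 1 by asymmetric Mukaiyama–Michael addition and enolate alkylation.
4. Ring order: the carbocycle (ring B) comes from 1; the oxygen ring (ring C) is closed in the key step.

Key step: step 6

Assumption: in step 1 the (S)-oxazaborolidinium catalyst is taken to attack the enone face that gives (R)-configured C5; its sense of induction on an α-methyl enone is to be checked in a first run, and the equally available (R)-catalyst is used if the opposite face reacts.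

**Step 1**
Reactants: 1 2-methylcyclohex-2-en-1-one; 2 1-methoxy-2-methyl-1-(trimethylsilyloxy)prop-1-ene
Product: 3 methyl 2-methyl-2-[(1R)-2-methyl-3-(trimethylsilyloxy)cyclohex-2-en-1-yl]propanoate
Conditions: oxazaborolidinium triflimide from (S)-1-(2-methylphenyl)-3,3-diphenyltetrahydro-1H,3H-pyrrolo[1,2-c][1,3,2]oxazaborole and HNTf2 (20 mol%), Ph3PO (25 mol%), toluene, −20 °C; Et3N quench, non-aqueous work-up
Reagents that add atoms: none
Why: Catalytic asymmetric Mukaiyama–Michael addition, a reaction type established for silyl ketene acetals and cyclic enones under chiral oxazaborolidinium catalysis: the boron-bound enone is attacked at C5 by the nucleophilic carbon of 2 on the face left open by the catalyst, which sets C5, and silyl transfer to the enolate oxygen (free Me3Si+ being held by Ph3PO) leaves the regiodefined C9=C10 enol silane.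

**Step 2**
Reactants: 3 enol silane; 4 tert-butyl bromoacetate
Product: 6 tert-butyl 2-[(1S,6R)-6-(1-methoxy-2-methyl-1-oxopropan-2-yl)-1-methyl-2-oxocyclohexyl]acetate, via benzyltrimethylammonium enolate 5 (not isolated)
Conditions: BnMe3NF (anhydrous), 4 Å MS, THF, −20 °C to rt
Reagents that add atoms: none
Why: Fluoride-promoted regiospecific alkylation of a silyl enol ether: desilylation gives the tetrasubstituted enolate 5 without equilibration and without a nucleophile that would attack the esters, and C10 attacks the bromoacetate on the face anti to the C5 side chain (held pseudoaxial by allylic strain with the C10 methyl), which sets quaternary C10 with the acetate arm trans to that side chain.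

**Step 3**
Reactants: 6 ketone
Product: 8 tert-butyl 2-[(1S,6R)-6-(1-methoxy-2-methyl-1-oxopropan-2-yl)-1,3-dimethyl-2-oxocyclohexyl]acetate (C8 epimer mixture), via lithium enolate 7 (not isolated)
Conditions: LDA, THF, −78 °C; MeI, −78 to 0 °C
Reagents that add atoms: iodomethane, CI
Why: Kinetic ketone enolate alkylation: C8 is the only enolisable position of the ketone (C10 is quaternary) and is far more acidic than the ester CH2, so LDA gives enolate 7 and MeI methylates C8; the new C8 centre is an epimer mixture of no consequence because it becomes sp2 in step 4.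

**Step 4**
Reactants: 8 methyl ketone
Product: 10 tert-butyl 2-[(1S,6R)-6-(1-methoxy-2-methyl-1-oxopropan-2-yl)-1,3-dimethyl-2-(trifluoromethylsulfonyloxy)cyclohex-2-en-1-yl]acetate, via potassium enolate 9 (not isolated)
Conditions: KHMDS, THF, −78 to 0 °C; PhNTf2, 0 °C to rt
Reagents that add atoms: N-phenylbis(trifluoromethanesulfonimide), O=S(=O)(N(c1ccccc1)S(=O)(=O)C(F)(F)F)C(F)(F)F
Why: Enol triflate formation: the ketone can enolise only towards C8, so KHMDS gives the tetrasubstituted enolate 9 from either C8 epimer and PhNTf2 sulfonylates its oxygen.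

**Step 5**
Reactants: 10 enol triflate
Product: 11 tert-butyl 2-[(1S,6R)-2-ethenyl-6-(1-methoxy-2-methyl-1-oxopropan-2-yl)-1,3-dimethylcyclohex-2-en-1-yl]acetate
Conditions: Pd(PPh3)4 (5 mol%), LiCl, tributyl(vinyl)stannane, THF, reflux
Reagents that add atoms: tributyl(vinyl)stannane, C=C[Sn](CCCC)(CCCC)CCCC
Why: Stille coupling: oxidative addition of the vinyl triflate to zerovalent palladium, chloride exchange, transmetalation with the vinylstannane and reductive elimination give the diene with the ring double bond fixed at C8=C9.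

**Step 6**
Reactants: 11 vinylcyclohexene diester; 12 ethyl pyruvate
Product: 13 ethyl (2R,5S,6R,8aR)-5-(2-tert-butoxy-2-oxoethyl)-6-(1-methoxy-2-methyl-1-oxopropan-2-yl)-2,5,8a-trimethyl-3,5,6,7,8,8a-hexahydro-2H-chromene-2-carboxylate
Conditions: Cu(OTf)2 (20 mol%), 2,2′-isopropylidenebis[(4R)-4-tert-butyl-2-oxazoline] (22 mol%), 4 Å MS, CH2Cl2, −20 °C to rt
Reagents that add atoms: none
Why: Proposed new method: two-point chelation of ethyl pyruvate to the divalent copper bis(oxazoline) centre lowers the C=O LUMO so that the diene of 11 adds across it in a concerted but strongly asynchronous [4+2], C12 bonding first to the ketone carbon and oxygen then closing on C8 as positive charge develops at that tertiary allylic position; the closest known reaction type is the copper bis(oxazoline)-catalysed oxo-Diels–Alder reaction of α-keto esters and glyoxylates with oxygenated or terminally unsubstituted 1,3-dienes, which has not been shown for a carbocyclic diene whose oxygen-accepting terminus is fully substituted. The dihydropyran (ring C) is closed by the cycloaddition itself, both of its new bonds (C12–C13 and C8–O) forming in this one step. C8 is set by substrate control: in the half-chair of 11 with the C5 side chain equatorial the C10 methyl is pseudoaxial on the β face, so the dienophile should approach the α face and place oxygen anti to that methyl. C13 is set by the endo position of the copper-bound ester (methyl exo), which puts the C13 methyl syn to the C8 methyl that sits on the inside of the diene; the (R,R) ligand is chosen because the square-planar pyruvate chelate of its antipode exposes the opposite (si) face, so that catalyst preference and the α-face/endo approach should be matched. The step needs ring closure to win over proton loss from the allyl cation-like intermediate and needs the diene to reach an s-cis geometry despite the C8 methyl; the clash of quaternary C10 with the vinyl group in the s-trans form, the tertiary allylic character of C8 and the non-basic, dry, cold medium are relied on for this.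

**Step 7**
Reactants: 13 dihydropyran triester
Product: 14 ethyl (2R,4aR,5S,6R,8aR)-5-(2-tert-butoxy-2-oxoethyl)-6-(1-methoxy-2-methyl-1-oxopropan-2-yl)-2,5,8a-trimethyloctahydro-2H-chromene-2-carboxylate
Conditions: H2 (4 atm), PtO2, EtOAc, rt
Reagents that add atoms: none
Why: Heterogeneous catalytic hydrogenation with syn delivery of H2 to the α face of C9=C11, the β face being covered by the axial methyls on C10 and C8, which sets C9 (H α) and gives the trans-fused bicycle; platinum is chosen over palladium to limit hydrogenolysis of the allylic C8–O bond.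

**Step 8**
Reactants: 14 saturated triester
Product: 16 tert-butyl 2-[(2R,4aR,5S,6R,8aR)-2-formyl-6-(1-methoxy-2-methyl-1-oxopropan-2-yl)-2,5,8a-trimethyloctahydro-2H-chromen-5-yl]acetate, via aluminium hemiacetal 15 (not isolated)
Conditions: iBu2AlH (1.1 equiv), CH2Cl2, −78 °C; MeOH, then aq. potassium sodium tartrate
Reagents that add atoms: none
Why: Partial ester reduction with iBu2AlH: aluminium chelated between the ring oxygen and the C13 ester carbonyl activates this ester and holds the tetrahedral aluminate 15 at −78 °C until work-up, while the tert-butyl ester and the methyl ester on quaternary C4 are sterically shielded; C13 is quaternary and cannot epimerise.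

**Step 9**
Reactants: 16 aldehyde diester
Product: 17 2-[(2R,4aR,5S,6R,8aR)-2-formyl-6-(1-methoxy-2-methyl-1-oxopropan-2-yl)-2,5,8a-trimethyloctahydro-2H-chromen-5-yl]acetic acid
Conditions: CF3CO2H–CH2Cl2 (1:4), 0 °C to rt
Reagents that add atoms: none
Why: Acidolysis of the tert-butyl ester by alkyl–oxygen cleavage (loss of isobutene), placed here because the ring ether is still deactivated by the formyl group on C13, whereas after step 10 it would be a tertiary allylic ether able to ionise at C13.

**Step 10**
Reactants: 17 aldehyde acid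
Product: 19 2-[(2R,4aR,5S,6R,8aR)-2-ethenyl-6-(1-methoxy-2-methyl-1-oxopropan-2-yl)-2,5,8a-trimethyloctahydro-2H-chromen-5-yl]acetic acid, via potassium carboxylate 18 (not isolated)
Conditions: Ph3PCH3Br (4 equiv), KOtBu (4 equiv), THF, 0 °C to rt; aq. NaH2PO4 work-up
Reagents that add atoms: methyltriphenylphosphonium bromide, C[P+](c1ccccc1)(c1ccccc1)c1ccccc1.[Br-]
Why: Wittig methylenation: one equivalent of base turns the acid into the inert carboxylate 18 and the non-stabilised ylide converts the hindered, non-enolisable aldehyde into the vinyl group without touching the methyl ester or C13.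

**Step 11**
Reactants: 19 vinyl acid methyl ester
Product: 20 2-[(2R,4aR,5S,6R,8aR)-5-(carboxymethyl)-2-ethenyl-2,5,8a-trimethyloctahydro-2H-chromen-6-yl]-2-methylpropanoic acid (CNP0186744.2)
Conditions: NaSEt, DMF, 80 °C (degassed); aq. NaH2PO4 work-up (pH 4)
Reagents that add atoms: none
Why: Nucleophilic dealkylation of a hindered methyl ester: the thiolate attacks the methyl carbon (SN2), which is insensitive to crowding at the acyl carbon on quaternary C4, and neither the vinyl group nor the base-stable tertiary allylic ether is affected.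

**Compound list**
1 | 2-methylcyclohex-2-en-1-one | CC1=CCCCC1=O | starting material
2 | 1-methoxy-2-methyl-1-(trimethylsilyloxy)prop-1-ene | COC(O[Si](C)(C)C)=C(C)C | starting material
3 | methyl 2-methyl-2-[(1R)-2-methyl-3-(trimethylsilyloxy)cyclohex-2-en-1-yl]propanoate | C[Si](C)(C)OC1=C(C)[C@H](C(C)(C)C(=O)OC)CCC1 | intermediate
4 | tert-butyl bromoacetate | BrCC(=O)OC(C)(C)C | starting material
5 | benzyltrimethylammonium (3R)-3-(1-methoxy-2-methyl-1-oxopropan-2-yl)-2-methylcyclohex-1-en-1-olate | [O-]C1=C(C)[C@H](C(C)(C)C(=O)OC)CCC1.C[N+](C)(C)Cc1ccccc1 | intermediate (not isolated)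
6 | tert-butyl 2-[(1S,6R)-6-(1-methoxy-2-methyl-1-oxopropan-2-yl)-1-methyl-2-oxocyclohexyl]acetate | O=C1[C@@](C)(CC(=O)OC(C)(C)C)[C@H](C(C)(C)C(=O)OC)CCC1 | intermediate
7 | lithium enolate of 6 (C8=C9) | [Li+].[O-]C=1[C@@](C)(CC(=O)OC(C)(C)C)[C@H](C(C)(C)C(=O)OC)CCC=1 | intermediate (not isolated)
8 | tert-butyl 2-[(1S,6R)-6-(1-methoxy-2-methyl-1-oxopropan-2-yl)-1,3-dimethyl-2-oxocyclohexyl]acetate (C8 epimer mixture) | O=C1[C@@](C)(CC(=O)OC(C)(C)C)[C@H](C(C)(C)C(=O)OC)CCC1C | intermediate
9 | potassium enolate of 8 (C8=C9) | [K+].[O-]C=1[C@@](C)(CC(=O)OC(C)(C)C)[C@H](C(C)(C)C(=O)OC)CCC=1C | intermediate (not isolated)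
10 | tert-butyl 2-[(1S,6R)-6-(1-methoxy-2-methyl-1-oxopropan-2-yl)-1,3-dimethyl-2-(trifluoromethylsulfonyloxy)cyclohex-2-en-1-yl]acetate | O=S(=O)(OC=1[C@@](C)(CC(=O)OC(C)(C)C)[C@H](C(C)(C)C(=O)OC)CCC=1C)C(F)(F)F | intermediate
11 | tert-butyl 2-[(1S,6R)-2-ethenyl-6-(1-methoxy-2-methyl-1-oxopropan-2-yl)-1,3-dimethylcyclohex-2-en-1-yl]acetate | C=CC=1[C@@](C)(CC(=O)OC(C)(C)C)[C@H](C(C)(C)C(=O)OC)CCC=1C | intermediate
12 | ethyl pyruvate | CCOC(=O)C(C)=O | starting material
13 | ethyl (2R,5S,6R,8aR)-5-(2-tert-butoxy-2-oxoethyl)-6-(1-methoxy-2-methyl-1-oxopropan-2-yl)-2,5,8a-trimethyl-3,5,6,7,8,8a-hexahydro-2H-chromene-2-carboxylate | CCOC(=O)[C@@]1(C)CC=C2[C@@](C)(CC(=O)OC(C)(C)C)[C@H](C(C)(C)C(=O)OC)CC[C@@]2(C)O1 | intermediate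
14 | ethyl (2R,4aR,5S,6R,8aR)-5-(2-tert-butoxy-2-oxoethyl)-6-(1-methoxy-2-methyl-1-oxopropan-2-yl)-2,5,8a-trimethyloctahydro-2H-chromene-2-carboxylate | CCOC(=O)[C@@]1(C)CC[C@@H]2[C@@](C)(CC(=O)OC(C)(C)C)[C@H](C(C)(C)C(=O)OC)CC[C@@]2(C)O1 | intermediate
15 | diisobutylaluminium ethyl hemiacetal of aldehyde 16 | CCOC(O[Al](CC(C)C)CC(C)C)[C@@]1(C)CC[C@@H]2[C@@](C)(CC(=O)OC(C)(C)C)[C@H](C(C)(C)C(=O)OC)CC[C@@]2(C)O1 | intermediate (not isolated)
16 | tert-butyl 2-[(2R,4aR,5S,6R,8aR)-2-formyl-6-(1-methoxy-2-methyl-1-oxopropan-2-yl)-2,5,8a-trimethyloctahydro-2H-chromen-5-yl]acetate | O=C[C@@]1(C)CC[C@@H]2[C@@](C)(CC(=O)OC(C)(C)C)[C@H](C(C)(C)C(=O)OC)CC[C@@]2(C)O1 | intermediate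
17 | 2-[(2R,4aR,5S,6R,8aR)-2-formyl-6-(1-methoxy-2-methyl-1-oxopropan-2-yl)-2,5,8a-trimethyloctahydro-2H-chromen-5-yl]acetic acid | O=C[C@@]1(C)CC[C@@H]2[C@@](C)(CC(=O)O)[C@H](C(C)(C)C(=O)OC)CC[C@@]2(C)O1 | intermediate
18 | potassium carboxylate of 17 | O=C[C@@]1(C)CC[C@@H]2[C@@](C)(CC(=O)[O-])[C@H](C(C)(C)C(=O)OC)CC[C@@]2(C)O1.[K+] | intermediate (not isolated)
19 | 2-[(2R,4aR,5S,6R,8aR)-2-ethenyl-6-(1-methoxy-2-methyl-1-oxopropan-2-yl)-2,5,8a-trimethyloctahydro-2H-chromen-5-yl]acetic acid | C=C[C@@]1(C)CC[C@@H]2[C@@](C)(CC(=O)O)[C@H](C(C)(C)C(=O)OC)CC[C@@]2(C)O1 | intermediate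
20 | 2-[(2R,4aR,5S,6R,8aR)-5-(carboxymethyl)-2-ethenyl-2,5,8a-trimethyloctahydro-2H-chromen-6-yl]-2-methylpropanoic acid | C=C[C@@]1(C)CC[C@@H]2[C@@](C)(CC(=O)O)[C@H](C(C)(C)C(=O)O)CC[C@@]2(C)O1 | target

**Total step count:** 11. **Longest linear sequence:** 11 steps (from 1).

**Steps most likely to fail**

Step 6 (labelled step). The polarised cycloaddition may be diverted into proton loss from the allyl cation-like intermediate, giving open-chain products instead of ring closure. The twisted diene, with its C8 methyl on the inside, may also fail to engage, or facial and endo control may erode; the product's tertiary allylic C8–O bond could ionise on the Lewis acid. Fallback by known reactions, setting out from 10 and rejoining at 13: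
- Stille coupling of 10 with tributyl(1-ethoxyvinyl)stannane (Pd(PPh3)4, LiCl, THF, reflux) should give the 2-ethoxydiene F1.
- Hydrolysis of its enol ether (1 M HCl, THF) should give the methyl enone F2.
- TMSOTf/Et3N (CH2Cl2, 0 °C) should convert this into the 2-(trimethylsilyloxy)diene F3.
- Copper bis(oxazoline)-catalysed Mukaiyama aldol addition of F3 to ethyl pyruvate 12 (Cu(OTf)2, the same (R,R) ligand, THF, −78 °C) should give the silylated aldol F4 and, after acidic work-up, the tertiary α-hydroxy ester F5, with C13 set by the catalyst.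
- Luche reduction (NaBH4, CeCl3·7H2O, MeOH) should give the allylic diol F6 as C11 epimers, both of which are usable.
- Catalytic camphorsulfonic acid (CH2Cl2, 0 °C) should ionise the C11 allylic alcohol with allylic transposition; the C13 hydroxyl should then capture C8 anti to the C10 methyl and close the dihydropyran 13. This is the same type of closure by which tertiary allylic diols of this family form their cyclic ethers.

Step 1. The α-methyl group may change how the enone binds to the catalyst, so that enantioselectivity is poor or addition is slow. Fallback, setting out from 1 and 2 and rejoining at 6: the addition is run with an achiral catalyst (HNTf2, 1 mol%, CH2Cl2, −78 °C), giving 3 together with its enantiomer, the (1S)-enol silane F7. Alkylation as in step 2 then passes through the enantiomeric enolate F8 and gives racemic ketone, that is 6 with the (1R,6S)-ketone F9. Preparative chromatography on a chiral stationary phase (supercritical CO2/alcohol) delivers 6, and F9 is discarded.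

Step 7. Uptake of hydrogen at the trisubstituted alkene between two fully substituted carbons may be very slow, and forcing conditions may cause hydrogenolysis of the allylic C8–O bond or loss of facial control. Fallback, setting out from 13 and rejoining at 14: radical hydrogenation by hydrogen-atom transfer with tris(2,2,6,6-tetramethylheptane-3,5-dionato)manganese, Mn(dpm)3 (cat.), PhSiH3 and tBuOOH in iPrOH at rt. A hydrogen atom adds to C11 and the tertiary C9 radical is reduced to the thermodynamically preferred trans ring fusion, without a metal surface and without acid.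

**Further compounds**
F1 | step 6 | tert-butyl 2-[(1S,6R)-2-(1-ethoxyethenyl)-6-(1-methoxy-2-methyl-1-oxopropan-2-yl)-1,3-dimethylcyclohex-2-en-1-yl]acetate | C=C(OCC)C=1[C@@](C)(CC(=O)OC(C)(C)C)[C@H](C(C)(C)C(=O)OC)CCC=1C
F2 | step 6 | tert-butyl 2-[(1S,6R)-2-acetyl-6-(1-methoxy-2-methyl-1-oxopropan-2-yl)-1,3-dimethylcyclohex-2-en-1-yl]acetate | CC(=O)C=1[C@@](C)(CC(=O)OC(C)(C)C)[C@H](C(C)(C)C(=O)OC)CCC=1C
F3 | step 6 | tert-butyl 2-[(1S,6R)-6-(1-methoxy-2-methyl-1-oxopropan-2-yl)-1,3-dimethyl-2-[1-(trimethylsilyloxy)ethenyl]cyclohex-2-en-1-yl]acetate | C=C(O[Si](C)(C)C)C=1[C@@](C)(CC(=O)OC(C)(C)C)[C@H](C(C)(C)C(=O)OC)CCC=1C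
F4 | step 6 | ethyl (2R)-2-methyl-4-oxo-4-(ring B cyclohexenyl of F2)-2-(trimethylsilyloxy)butanoate | CCOC(=O)[C@@](O[Si](C)(C)C)(C)CC(=O)C=1[C@@](C)(CC(=O)OC(C)(C)C)[C@H](C(C)(C)C(=O)OC)CCC=1C
F5 | step 6 | ethyl (2R)-2-hydroxy-2-methyl-4-oxo-4-(ring B cyclohexenyl of F2)butanoate | CCOC(=O)[C@@](O)(C)CC(=O)C=1[C@@](C)(CC(=O)OC(C)(C)C)[C@H](C(C)(C)C(=O)OC)CCC=1C
F6 | step 6 | ethyl (2R)-2,4-dihydroxy-2-methyl-4-(ring B cyclohexenyl of F2)butanoate (C11 epimers) | CCOC(=O)[C@@](O)(C)CC(O)C=1[C@@](C)(CC(=O)OC(C)(C)C)[C@H](C(C)(C)C(=O)OC)CCC=1C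
F7 | step 1 | methyl 2-methyl-2-[(1S)-2-methyl-3-(trimethylsilyloxy)cyclohex-2-en-1-yl]propanoate | C[Si](C)(C)OC1=C(C)[C@@H](C(C)(C)C(=O)OC)CCC1
F8 | step 1 | benzyltrimethylammonium (3S)-3-(1-methoxy-2-methyl-1-oxopropan-2-yl)-2-methylcyclohex-1-en-1-olate | [O-]C1=C(C)[C@@H](C(C)(C)C(=O)OC)CCC1.C[N+](C)(C)Cc1ccccc1
F9 | step 1 | tert-butyl 2-[(1R,6S)-6-(1-methoxy-2-methyl-1-oxopropan-2-yl)-1-methyl-2-oxocyclohexyl]acetate | O=C1[C@](C)(CC(=O)OC(C)(C)C)[C@@H](C(C)(C)C(=O)OC)CCC1
F0 | step 7 | none | none
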